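Read at 15.0 min, the larch and cedar runs show substrate at 0% and 0%, yet target stands at 39% in larch and lower, at 26%, in cedar.

all flasks: enzyme 0.01 mol%

|  | substrate | remark | time |
|---|---|---|---|
| larch | 0.047 M | run made earlier |  |
| cedar | 0.11 M | run made earlier |  |
| flask | 0.070 M |  | 1.0 h |

| run | time / min | target / % | substrate / % |
|---|---|---|---|
| larch | 1.50 | 9 | 71 |
| larch | 5.00 | 53 | 12 |
| larch | 15.0 | 39 | 0 |
| larch | 50.0 | 3 | 1 |
| cedar | 1.50 | 4 | 65 |
| cedar | 5.00 | 29 | 19 |
| cedar | 15.0 | 26 | 0 |
| cedar | 50.0 | 8 | 0 |

(readings scatter by 2 percentage points)

- a reading or a percentage of target counts all its forms, free or not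
- a reading of substrate is of its free form alone

* time up to 1.0 h at which target stands highest
* the amount of target, in percent of the substrate charged, at that time
* earliest time at which at least nineteen twentieths of that best amount are there
* latest time at which they still are

My own reckoning compares two rates. By 5.00 min substrate reads 12% of its charge in larch and 19% in cedar, and I take these shares of two different charges as an enzyme route whose rate goes with the enzyme present, so with the charge at a held loading. A loss taking two substrate goes with c_substrate squared, so the ratio of the two rates should go as one over the charge. This is an assumption, tested below.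

Target also decays: the summed readings of both runs from 15.0 min to 50.0 min give 0.0508 min⁻¹. Brought back to 5.00 min at that rate, the readings at 15.0 min give an estimate of the target formed, 64.8% in larch and 43.2% in cedar. That estimate over the rest of the charge serves as a selectivity factor, and multiplying it by the charge gives the crossover charge, where that factor would be one. Larch reads 0.0865 M and cedar 0.0836 M, with a mean of 0.0851 M. The flask, charged at 0.070 M, should therefore peak near 54.9%.

The forecast, noting that “Target yield falls with concentration”, gives 43% at 0.125 h, with a window from 0.1 h to 0.17 h. Its best lies below my 54.9%.

The flask peaks at 61.0% at 0.112 h, and holds the required amount from 0.102 h to 0.131 h.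

    target → over-reaction product (k = 0.0660 min⁻¹)
    substrate + target ⇌ idle adduct, settled at all times (K = 28.0 L mol⁻¹)
    2 substrate → self-condensation product (k = 1.10 L mol⁻¹ min⁻¹)
    substrate + enzyme → target + enzyme, rate k4*[substrate]*[enzyme]/(1 + ([substrate]/Km4) + ([substrate]/Ksi4)^2) (0.0520 M, 5.90 mM, k = 14000 L mol⁻¹ s⁻¹)

At that peak the flask holds 29.5% of self-condensation product, and its charge times selectivity factor, taken with the best amount of target, is 0.109 M. The neighbour, charged with 0.12 M, was reckoned from the crossover charge at 41.5%. It reaches 49.4%, above that reckoning, and ends with 44.4% of self-condensation product. Its charge times selectivity factor, taken the same way, is 0.117 M.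

The runs are calculated on assumed constants, and the scatter is random.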